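**Retrosynthetic overview**
1. Target ⇒ fluoride removal of two TBS ethers and one aryl SEM ether; aryl–C1' bond from an arylcopper (from 2-bromo-4-methoxy-6-methylphenol) and a C16 allylic bromide by SN2.
2. C16 chain ⇒ C4'–C5' bond by a catalytic enantioselective vinylogous Mukaiyama aldol between C15 enal 9 and silyl dienolate 12 (from ethyl 3-methylbut-2-enoate); this sets 5'R and the 2'E olefin.
3. Enal 9 ⇒ C12'–C13' bond by Brown carbonyl allylation of 8-oxogeranyl acetate (sets 12'R); allyl → prenyl by cross-metathesis.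
4. 8-Oxogeranyl acetate ⇒ geranyl acetate by SeO2 allylic oxidation.
5. No ring is built; the arene is bought as 4-methoxy-2-methylphenol.

Assumption: (+)-Ipc2B(allyl) (pentane solution, the antipode derived from (−)-α-pinene), LiN(i-Pr)2 solution and the (R,R)-bisphosphoramide catalyst are used as purchased or literature-known reagents and are not numbered.

**Route**

Step 1
Reactants: 1 geranyl acetate
Product: 2 (2E,6E)-8-hydroxy-3,7-dimethylocta-2,6-dien-1-yl acetate
Conditions: SeO2 (0.1 equiv), salicylic acid (0.1 equiv), t-BuOOH (70% aq., 3.5 equiv), CH2Cl2, rt, 24 h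
Reagents that add atoms: SeO2 (catalytic oxygen-transfer agent), O=[Se]=O; tert-butyl hydroperoxide (stoichiometric oxygen source), CC(C)(C)OO
Why: Sharpless-type SeO2 allylic oxidation (ene reaction then [2,3]-shift) attacks the E-methyl of the electron-richer terminal trisubstituted olefin and leaves the acetate-deactivated 2,3-olefin alone.

Step 2
Reactants: 2 (2E,6E)-8-hydroxy-3,7-dimethylocta-2,6-dien-1-yl acetate
Product: 3 (2E,6E)-3,7-dimethyl-8-oxoocta-2,6-dien-1-yl acetate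
Conditions: MnO2 (15 equiv), CH2Cl2, rt
Reagents that add atoms: none
Why: MnO2 oxidation of a primary allylic alcohol gives the E-enal without olefin isomerisation or over-oxidation.

Step 3
Reactants: 3 (2E,6E)-3,7-dimethyl-8-oxoocta-2,6-dien-1-yl acetate
Product: 5 (2E,6E,8R)-8-hydroxy-3,7-dimethylundeca-2,6,10-trien-1-yl acetate, via O-diisopinocampheylboryl borinate 4 (not isolated)
Conditions: (+)-Ipc2B(allyl) (1.3 equiv), Et2O/pentane, −100 → −78 °C; then NaBO3·4H2O, THF/H2O, rt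
Reagents that add atoms: (+)-B-allyldiisopinocampheylborane, C=CCB([C@@H]1[C@@H](C)[C@@H]2C[C@H](C1)C2(C)C)[C@@H]1[C@@H](C)[C@@H]2C[C@H](C1)C2(C)C
Why: Brown asymmetric carbonyl allylation through a chair Zimmerman–Traxler transition state, in which the (−)-α-pinene-derived reagent adds to the Re face of the α-methyl enal to set 8R (expected ≥95% ee at −100 °C, checked by Mosher ester), with mild perborate work-up sparing the acetate.

Step 4
Reactants: 5 (2E,6E,8R)-8-hydroxy-3,7-dimethylundeca-2,6,10-trien-1-yl acetate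
Product: 6 (2E,6E,8R)-8-(tert-butyldimethylsilyloxy)-3,7-dimethylundeca-2,6,10-trien-1-yl acetate
Conditions: TBSCl, imidazole, DMAP (cat.), DMF, rt
Reagents that add atoms: tert-butyldimethylsilyl chloride, CC(C)(C)[Si](C)(C)Cl
Why: Standard silyl ether formation protects the acid-sensitive secondary allylic alcohol with a group that survives every later step and falls to fluoride.

Step 5
Reactants: 6 (2E,6E,8R)-8-(tert-butyldimethylsilyloxy)-3,7-dimethylundeca-2,6,10-trien-1-yl acetate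
Product: 7 (2E,6E,8R)-8-(tert-butyldimethylsilyloxy)-3,7,11-trimethyldodeca-2,6,10-trien-1-yl acetate
Conditions: second-generation Grubbs catalyst (5 mol%), 2-methyl-2-butene/CH2Cl2 (1:1), 40 °C
Reagents that add atoms: 2-methyl-2-butene, CC=C(C)C
Why: Olefin cross-metathesis in excess 2-methyl-2-butene converts only the monosubstituted vinyl group into the prenyl terminus, because the trisubstituted olefins are inert to the catalyst.

Step 6
Reactants: 7 (2E,6E,8R)-8-(tert-butyldimethylsilyloxy)-3,7,11-trimethyldodeca-2,6,10-trien-1-yl acetate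
Product: 8 (2E,6E,8R)-8-(tert-butyldimethylsilyloxy)-3,7,11-trimethyldodeca-2,6,10-trien-1-ol
Conditions: K2CO3 (0.5 equiv), MeOH, 0 °C → rt
Reagents that add atoms: none
Why: Base-catalysed transesterification (methanolysis) removes the acetate while the secondary TBS ether is untouched.

Step 7
Reactants: 8 (2E,6E,8R)-8-(tert-butyldimethylsilyloxy)-3,7,11-trimethyldodeca-2,6,10-trien-1-ol
Product: 9 (2E,6E,8R)-8-(tert-butyldimethylsilyloxy)-3,7,11-trimethyldodeca-2,6,10-trienal
Conditions: MnO2 (15 equiv), CH2Cl2, rt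
Reagents that add atoms: none
Why: Chemoselective MnO2 allylic oxidation gives the geranial-type 2E enal without touching the silyl ether or the other olefins.

Step 8
Reactants: 10 ethyl 3-methylbut-2-enoate
Product: 12 tert-butyl[(1-ethoxy-3-methylbuta-1,3-dien-1-yl)oxy]dimethylsilane, via lithium dienolate 11 (not isolated)
Conditions: LiN(i-Pr)2 (1.1 equiv), THF, −78 °C; TBSCl, DMPU, −78 °C → rt; distil
Reagents that add atoms: tert-butyldimethylsilyl chloride, CC(C)(C)[Si](C)(C)Cl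
Why: Kinetic γ-deprotonation of the senecioate gives the extended enolate, which is O-silylated to the silyl ketene acetal (silyl dienol ether) needed for the Mukaiyama reaction.

Step 9
Reactants: 9 (2E,6E,8R)-8-(tert-butyldimethylsilyloxy)-3,7,11-trimethyldodeca-2,6,10-trienal; 12 tert-butyl[(1-ethoxy-3-methylbuta-1,3-dien-1-yl)oxy]dimethylsilane
Product: 14 ethyl (2E,5R,6E,10E,12R)-12-(tert-butyldimethylsilyloxy)-5-hydroxy-3,7,11,15-tetramethylhexadeca-2,6,10,14-tetraenoate, via trichlorosilyl ether 13 (not isolated)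
Conditions: 12 (1.5 equiv), SiCl4 (1.1 equiv), (R,R)-Denmark bisphosphoramide [pentane-1,5-diyl-linked bis-phosphoramide of (R)-N,N'-dimethyl-1,1'-binaphthyl-2,2'-diamine] (5 mol%), i-Pr2NEt (10 mol%), CH2Cl2, −78 °C; then aq. NaHCO3
Reagents that add atoms: none
Why: Lewis-base-activated SiCl4 vinylogous Mukaiyama aldol through an open transition state is γ-selective and gives the 2E enoate with conjugated aldehydes, and the catalyst enantiomer is the one that delivers the dienolate to the Re face to set 5R under catalyst control (sense confirmed by Mosher esters of 14).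

Step 10
Reactants: 14 ethyl (2E,5R,6E,10E,12R)-12-(tert-butyldimethylsilyloxy)-5-hydroxy-3,7,11,15-tetramethylhexadeca-2,6,10,14-tetraenoate
Product: 15 ethyl (2E,5R,6E,10E,12R)-5,12-bis(tert-butyldimethylsilyloxy)-3,7,11,15-tetramethylhexadeca-2,6,10,14-tetraenoate
Conditions: TBSCl, imidazole, DMAP (cat.), DMF, rt
Reagents that add atoms: tert-butyldimethylsilyl chloride, CC(C)(C)[Si](C)(C)Cl
Why: Silyl ether formation under mild base protects the new allylic carbinol without vinylogous elimination of the δ-hydroxy enoate.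

Step 11
Reactants: 15 ethyl (2E,5R,6E,10E,12R)-5,12-bis(tert-butyldimethylsilyloxy)-3,7,11,15-tetramethylhexadeca-2,6,10,14-tetraenoate
Product: 16 (2E,5R,6E,10E,12R)-5,12-bis(tert-butyldimethylsilyloxy)-3,7,11,15-tetramethylhexadeca-2,6,10,14-tetraen-1-ol
Conditions: i-Bu2AlH (2.5 equiv), CH2Cl2, −78 °C; aq. KNaC4H4O6 (potassium sodium tartrate)
Reagents that add atoms: none
Why: Hydride reduction of the enoate with i-Bu2AlH proceeds by clean 1,2-addition to the allylic alcohol with the olefin geometry retained.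

Step 12
Reactants: 16 (2E,5R,6E,10E,12R)-5,12-bis(tert-butyldimethylsilyloxy)-3,7,11,15-tetramethylhexadeca-2,6,10,14-tetraen-1-ol
Product: 17 (2E,5R,6E,10E,12R)-1-bromo-5,12-bis(tert-butyldimethylsilyloxy)-3,7,11,15-tetramethylhexadeca-2,6,10,14-tetraene
Conditions: CBr4 (1.3 equiv), PPh3 (1.4 equiv), 2,6-lutidine (cat.), CH2Cl2, −20 → 0 °C; used at once
Reagents that add atoms: carbon tetrabromide, BrC(Br)(Br)Br
Why: The Appel reaction converts the primary allylic alcohol into the bromide under neutral conditions (as for geraniol → geranyl bromide), so the silyl ethers and the E olefin survive.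

Step 13
Reactants: 18 4-methoxy-2-methylphenol
Product: 19 2-bromo-4-methoxy-6-methylphenol
Conditions: NBS (1.0 equiv), i-Pr2NH (10 mol%), CH2Cl2, 0 °C
Reagents that add atoms: N-bromosuccinimide, O=C1CCC(=O)N1Br
Why: Amine-catalysed electrophilic aromatic bromination goes ortho to the free hydroxyl, the only open ortho position, since para is blocked by OMe.

Step 14
Reactants: 19 2-bromo-4-methoxy-6-methylphenol
Product: 20 {2-[(2-bromo-4-methoxy-6-methylphenoxy)methoxy]ethyl}trimethylsilane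
Conditions: SEMCl (1.3 equiv), i-Pr2NEt (2 equiv), CH2Cl2, 0 °C → rt
Reagents that add atoms: 2-(trimethylsilyl)ethoxymethyl chloride, C[Si](C)(C)CCOCCl
Why: O-alkylation gives an acetal-type phenol ether that tolerates aryllithium chemistry (no retro-Brook shift as with aryl silyl ethers) and is later removed by fluoride instead of acid.

Step 15
Reactants: 20 {2-[(2-bromo-4-methoxy-6-methylphenoxy)methoxy]ethyl}trimethylsilane; 17 (2E,5R,6E,10E,12R)-1-bromo-5,12-bis(tert-butyldimethylsilyloxy)-3,7,11,15-tetramethylhexadeca-2,6,10,14-tetraene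
Product: 23 {2-[(2-{(2E,5R,6E,10E,12R)-5,12-bis(tert-butyldimethylsilyloxy)-3,7,11,15-tetramethylhexadeca-2,6,10,14-tetraen-1-yl}-4-methoxy-6-methylphenoxy)methoxy]ethyl}trimethylsilane, via aryllithium 21 (not isolated), via arylcopper 22 (not isolated)
Conditions: 20 (2.2 equiv), n-BuLi (2.1 equiv), THF, −78 °C; CuBr·SMe2 (2.2 equiv), −78 → −40 °C; 17 (1.0 equiv), −78 → 0 °C
Reagents that add atoms: none
Why: Bromine–lithium exchange, transmetalation to the arylcopper and SN2 aryl–allyl coupling at the primary allylic bromide (attack at the fully substituted γ-carbon is disfavoured) join the fragments with the 2E geometry retained.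

Step 16
Reactants: 23 {2-[(2-{(2E,5R,6E,10E,12R)-5,12-bis(tert-butyldimethylsilyloxy)-3,7,11,15-tetramethylhexadeca-2,6,10,14-tetraen-1-yl}-4-methoxy-6-methylphenoxy)methoxy]ethyl}trimethylsilane
Product: 25 2-[(2E,5R,6E,10E,12R)-5,12-dihydroxy-3,7,11,15-tetramethylhexadeca-2,6,10,14-tetraen-1-yl]-4-methoxy-6-methylphenol (CNP0269739.1), via SEM-protected diol 24 (not isolated)
Conditions: TBAF (8 equiv), THF, rt, 3 h; then DMPU, 4 Å MS, 65 °C
Reagents that add atoms: none
Why: Fluoride-induced desilylation removes both TBS ethers at rt and then fragments the aryl SEM ether (β-silyl elimination releasing phenoxide) on warming, a fully non-acidic global deprotection that cannot ionise the allylic carbinols or touch either stereocentre.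

**Compound list**
1 | geranyl acetate | CC(=O)OC/C=C(\C)CCC=C(C)C | starting material
2 | (2E,6E)-8-hydroxy-3,7-dimethylocta-2,6-dien-1-yl acetate | CC(=O)OC/C=C(\C)CC/C=C(\C)CO | intermediate
3 | (2E,6E)-3,7-dimethyl-8-oxoocta-2,6-dien-1-yl acetate | CC(=O)OC/C=C(\C)CC/C=C(\C)C=O | intermediate
4 | (2E,6E,8R)-8-[(diisopinocampheylboryl)oxy]-3,7-dimethylundeca-2,6,10-trien-1-yl acetate | CC(=O)OC/C=C(\C)CC/C=C(\C)[C@H](OB([C@@H]1[C@@H](C)[C@@H]2C[C@H](C1)C2(C)C)[C@@H]1[C@@H](C)[C@@H]2C[C@H](C1)C2(C)C)CC=C | intermediate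
5 | (2E,6E,8R)-8-hydroxy-3,7-dimethylundeca-2,6,10-trien-1-yl acetate | CC(=O)OC/C=C(\C)CC/C=C(\C)[C@H](O)CC=C | intermediate
6 | (2E,6E,8R)-8-(tert-butyldimethylsilyloxy)-3,7-dimethylundeca-2,6,10-trien-1-yl acetate | CC(=O)OC/C=C(\C)CC/C=C(\C)[C@H](O[Si](C)(C)C(C)(C)C)CC=C | intermediate
7 | (2E,6E,8R)-8-(tert-butyldimethylsilyloxy)-3,7,11-trimethyldodeca-2,6,10-trien-1-yl acetate | CC(=O)OC/C=C(\C)CC/C=C(\C)[C@H](O[Si](C)(C)C(C)(C)C)CC=C(C)C | intermediate
8 | (2E,6E,8R)-8-(tert-butyldimethylsilyloxy)-3,7,11-trimethyldodeca-2,6,10-trien-1-ol | OC/C=C(\C)CC/C=C(\C)[C@H](O[Si](C)(C)C(C)(C)C)CC=C(C)C | intermediate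
9 | (2E,6E,8R)-8-(tert-butyldimethylsilyloxy)-3,7,11-trimethyldodeca-2,6,10-trienal | O=C/C=C(\C)CC/C=C(\C)[C@H](O[Si](C)(C)C(C)(C)C)CC=C(C)C | intermediate
10 | ethyl 3-methylbut-2-enoate | CCOC(=O)C=C(C)C | starting material
11 | lithium 1-ethoxy-3-methylbuta-1,3-dien-1-olate | C=C(C)C=C([O-])OCC.[Li+] | intermediate
12 | tert-butyl[(1-ethoxy-3-methylbuta-1,3-dien-1-yl)oxy]dimethylsilane | C=C(C)C=C(OCC)O[Si](C)(C)C(C)(C)C | intermediate
13 | ethyl (2E,5R,6E,10E,12R)-12-(tert-butyldimethylsilyloxy)-3,7,11,15-tetramethyl-5-(trichlorosilyloxy)hexadeca-2,6,10,14-tetraenoate | CCOC(=O)/C=C(\C)C[C@@H](O[Si](Cl)(Cl)Cl)/C=C(\C)CC/C=C(\C)[C@H](O[Si](C)(C)C(C)(C)C)CC=C(C)C | intermediate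
14 | ethyl (2E,5R,6E,10E,12R)-12-(tert-butyldimethylsilyloxy)-5-hydroxy-3,7,11,15-tetramethylhexadeca-2,6,10,14-tetraenoate | CCOC(=O)/C=C(\C)C[C@@H](O)/C=C(\C)CC/C=C(\C)[C@H](O[Si](C)(C)C(C)(C)C)CC=C(C)C | intermediate
15 | ethyl (2E,5R,6E,10E,12R)-5,12-bis(tert-butyldimethylsilyloxy)-3,7,11,15-tetramethylhexadeca-2,6,10,14-tetraenoate | CCOC(=O)/C=C(\C)C[C@@H](O[Si](C)(C)C(C)(C)C)/C=C(\C)CC/C=C(\C)[C@H](O[Si](C)(C)C(C)(C)C)CC=C(C)C | intermediate
16 | (2E,5R,6E,10E,12R)-5,12-bis(tert-butyldimethylsilyloxy)-3,7,11,15-tetramethylhexadeca-2,6,10,14-tetraen-1-ol | OC/C=C(\C)C[C@@H](O[Si](C)(C)C(C)(C)C)/C=C(\C)CC/C=C(\C)[C@H](O[Si](C)(C)C(C)(C)C)CC=C(C)C | intermediate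
17 | (2E,5R,6E,10E,12R)-1-bromo-5,12-bis(tert-butyldimethylsilyloxy)-3,7,11,15-tetramethylhexadeca-2,6,10,14-tetraene | BrC/C=C(\C)C[C@@H](O[Si](C)(C)C(C)(C)C)/C=C(\C)CC/C=C(\C)[C@H](O[Si](C)(C)C(C)(C)C)CC=C(C)C | intermediate
18 | 4-methoxy-2-methylphenol | COc1ccc(O)c(C)c1 | starting material
19 | 2-bromo-4-methoxy-6-methylphenol | COc1cc(C)c(O)c(Br)c1 | intermediate
20 | {2-[(2-bromo-4-methoxy-6-methylphenoxy)methoxy]ethyl}trimethylsilane | COc1cc(C)c(OCOCC[Si](C)(C)C)c(Br)c1 | intermediate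
21 | [5-methoxy-3-methyl-2-{[2-(trimethylsilyl)ethoxy]methoxy}phenyl]lithium | COc1cc(C)c(OCOCC[Si](C)(C)C)c([Li])c1 | intermediate
22 | [5-methoxy-3-methyl-2-{[2-(trimethylsilyl)ethoxy]methoxy}phenyl]copper | COc1cc(C)c(OCOCC[Si](C)(C)C)c([Cu])c1 | intermediate
23 | SEM ether of 2-[(2E,5R,6E,10E,12R)-5,12-bis(tert-butyldimethylsilyloxy)-3,7,11,15-tetramethylhexadeca-2,6,10,14-tetraen-1-yl]-4-methoxy-6-methylphenol | COc1cc(C)c(OCOCC[Si](C)(C)C)c(C/C=C(\C)C[C@@H](O[Si](C)(C)C(C)(C)C)/C=C(\C)CC/C=C(\C)[C@H](O[Si](C)(C)C(C)(C)C)CC=C(C)C)c1 | intermediate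
24 | SEM ether of 2-[(2E,5R,6E,10E,12R)-5,12-dihydroxy-3,7,11,15-tetramethylhexadeca-2,6,10,14-tetraen-1-yl]-4-methoxy-6-methylphenol | COc1cc(C)c(OCOCC[Si](C)(C)C)c(C/C=C(\C)C[C@@H](O)/C=C(\C)CC/C=C(\C)[C@H](O)CC=C(C)C)c1 | intermediate
25 | 2-[(2E,5R,6E,10E,12R)-5,12-dihydroxy-3,7,11,15-tetramethylhexadeca-2,6,10,14-tetraen-1-yl]-4-methoxy-6-methylphenol | COc1cc(C)c(O)c(C/C=C(\C)C[C@@H](O)/C=C(\C)CC/C=C(\C)[C@H](O)CC=C(C)C)c1 | target

**Totals**
Total step count: 16. Longest linear sequence: 13 steps (steps 1–7, 9–12, 15, 16 from geranyl acetate).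

**Three steps most likely to fail, with fallbacks**

Step 9 (vinylogous aldol: ee, γ/α ratio and E/Z on this β,β-disubstituted enal are not precedented exactly, and I could not confirm from memory that the (R,R) catalyst gives Re-face attack; if Mosher analysis shows 5S, the (S,S) catalyst is used). The fallback sets out from 9 and comes back at 15. A TiCl4/i-Pr2NEt-mediated acetate aldol addition of (S)-3-acetyl-4-benzyl-1,3-thiazolidine-2-thione to 9 (CH2Cl2, −78 °C) gives the β-hydroxy N-acylthiazolidinethione F1. The (3R) sense is expected from the chelated transition state, the diastereomers are separable on silica, and the configuration is checked by Mosher analysis. Silylation (TBSOTf, 2,6-lutidine) gives the bis-silyl ether F2. Reduction with i-Bu2AlH at −78 °C releases the auxiliary and gives the β-silyloxy aldehyde F3. Ohira–Bestmann homologation (dimethyl (1-diazo-2-oxopropyl)phosphonate, K2CO3, MeOH) gives the terminal alkyne F4. Negishi carboalumination (AlMe3, Cp2ZrCl2, CH2Cl2) gives the (E)-alkenylalane F5 by syn-addition, and trapping with ethyl chloroformate gives ester 15 with the 2E geometry fixed.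

Step 15 (aryl–allyl coupling: SN2' attack, partial E/Z erosion or Wurtz-type loss of the valuable bromide). The fallback sets out from 16 and 20 and comes back at 23. Alcohol 16 is converted with ClCO2Me/pyridine (CH2Cl2, 0 °C) into the allylic methyl carbonate F6. Bromide 20 is converted by Miyaura borylation (B2pin2, Pd(dppf)Cl2, KOAc, dioxane, 80 °C) into the aryl pinacol boronate F7. A Pd(PPh3)4-catalysed allyl–aryl Suzuki–Miyaura coupling (K2CO3, THF/H2O, 60 °C) then attacks the less hindered primary terminus of the π-allyl complex and gives 23.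

Step 16 (cleavage of the hindered aryl SEM ether may need forcing conditions). The fallback sets out from 19 (together with 17) and comes back at 25, and avoids phenol protection altogether. Bromophenol 19 is treated with n-BuLi (2.1 equiv, THF, −78 → 0 °C) to give the O,C-dilithiated species lithium 2-lithio-4-methoxy-6-methylphenolate F8. With CuBr·SMe2 (10 mol%) this is C-allylated by bromide 17 to give the free phenol bis-silyl ether F9. TBAF in THF at rt then removes only the two TBS ethers and gives 25.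

**Further compounds**
F1 | step 9 | (3R,4E,8E,10R)-1-[(4S)-4-benzyl-2-thioxo-1,3-thiazolidin-3-yl]-10-(tert-butyldimethylsilyloxy)-3-hydroxy-5,9,13-trimethyltetradeca-4,8,12-trien-1-one | O=C(C[C@@H](O)/C=C(\C)CC/C=C(\C)[C@H](O[Si](C)(C)C(C)(C)C)CC=C(C)C)N1[C@@H](Cc2ccccc2)CSC1=S
F2 | step 9 | (3R,4E,8E,10R)-1-[(4S)-4-benzyl-2-thioxo-1,3-thiazolidin-3-yl]-3,10-bis(tert-butyldimethylsilyloxy)-5,9,13-trimethyltetradeca-4,8,12-trien-1-one | O=C(C[C@@H](O[Si](C)(C)C(C)(C)C)/C=C(\C)CC/C=C(\C)[C@H](O[Si](C)(C)C(C)(C)C)CC=C(C)C)N1[C@@H](Cc2ccccc2)CSC1=S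
F3 | step 9 | (3R,4E,8E,10R)-3,10-bis(tert-butyldimethylsilyloxy)-5,9,13-trimethyltetradeca-4,8,12-trienal | O=CC[C@@H](O[Si](C)(C)C(C)(C)C)/C=C(\C)CC/C=C(\C)[C@H](O[Si](C)(C)C(C)(C)C)CC=C(C)C
F4 | step 9 | (4R,5E,9E,11R)-4,11-bis(tert-butyldimethylsilyloxy)-6,10,14-trimethylpentadeca-5,9,13-trien-1-yne | C#CC[C@@H](O[Si](C)(C)C(C)(C)C)/C=C(\C)CC/C=C(\C)[C@H](O[Si](C)(C)C(C)(C)C)CC=C(C)C
F5 | step 9 | [(1E,4R,5E,9E,11R)-4,11-bis(tert-butyldimethylsilyloxy)-2,6,10,14-tetramethylpentadeca-1,5,9,13-tetraen-1-yl]dimethylalane | C[Al](C)/C=C(\C)C[C@@H](O[Si](C)(C)C(C)(C)C)/C=C(\C)CC/C=C(\C)[C@H](O[Si](C)(C)C(C)(C)C)CC=C(C)C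
F6 | step 15 | (2E,5R,6E,10E,12R)-5,12-bis(tert-butyldimethylsilyloxy)-3,7,11,15-tetramethylhexadeca-2,6,10,14-tetraen-1-yl methyl carbonate | COC(=O)OC/C=C(\C)C[C@@H](O[Si](C)(C)C(C)(C)C)/C=C(\C)CC/C=C(\C)[C@H](O[Si](C)(C)C(C)(C)C)CC=C(C)C
F7 | step 15 | 2-[5-methoxy-3-methyl-2-{[2-(trimethylsilyl)ethoxy]methoxy}phenyl]-4,4,5,5-tetramethyl-1,3,2-dioxaborolane | COc1cc(C)c(OCOCC[Si](C)(C)C)c(B2OC(C)(C)C(C)(C)O2)c1
F8 | step 16 | lithium 2-lithio-4-methoxy-6-methylphenolate | [Li]Oc1c(C)cc(OC)cc1[Li]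
F9 | step 16 | 2-[(2E,5R,6E,10E,12R)-5,12-bis(tert-butyldimethylsilyloxy)-3,7,11,15-tetramethylhexadeca-2,6,10,14-tetraen-1-yl]-4-methoxy-6-methylphenol | COc1cc(C)c(O)c(C/C=C(\C)C[C@@H](O[Si](C)(C)C(C)(C)C)/C=C(\C)CC/C=C(\C)[C@H](O[Si](C)(C)C(C)(C)C)CC=C(C)C)c1
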